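(Readings and results are calculated for an exercise, noise included.)

- A leftover is written into this row: partner is charged below the substrate at 0.900 equiv, which makes it the limiting reagent, so by the proposed steps product stands at 90.0% of the substrate charged or lower, and 10.0% or more stays behind in some other form.

| flask | substrate | partner | free catalyst | remark | time |
|---|---|---|---|---|---|
| beta | 13 mM (in portions, 4) | 0.90 equiv | 5 mol% | run made earlier; portions every 40 s |  |
| west | 20 mM (in portions, 4) | 0.900 equiv | 5 mol% | the portions of substrate follow each other after 40 s, the first at the start | 12 min |
| east | 20 mM (in portions, 4) | 0.900 equiv | 10 mol% | the portions of substrate follow each other after 40 s, the first at the start | 12 min |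
| north | 20 mM (in portions, 4) | 0.900 equiv | 20 mol% | the portions of substrate follow each other after 40 s, the first at the start | 12 min |
| north-east | 20 mM (in portions, 4) | 0.900 equiv | 40 mol% | the portions of substrate follow each other after 40 s, the first at the start | 12 min |

beta run (percent of the substrate charged): time / min: product / % = 0.333: 0; 0.667: 0.3; 1.00: 0.3; 1.33: 0.7; 1.50: 1.1; 2.00: 2.7; 2.50: 4.6

(standard deviation of a reading: 0.3 percentage points)

1. amount of product at the end, in percent of the substrate charged for west, east, north, north-east, in this order
2. the course of these numbers from the first flask to the last (rises all the way / hardly changes / falls all the way / rises, then falls / falls, then rises)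

- the analysis behind the earlier runs scatters by 0.3 percentage points, standard deviation
- steps that have been proposed: substrate + free catalyst -> free catalyst + open intermediate; free catalyst + product -> spent catalyst; free catalyst + open intermediate <-> catalyst intermediate; partner + catalyst intermediate -> free catalyst + product
- "hardly changes" means that all values lie within two and a half points (for a concentration: within two and a half percent of the largest)
- no earlier run changes the charge of free catalyst; that part of a forecast is a guess

- The first instants are read in beta, where product shows 0.3% at 1.00 min against a scatter of 0.3 percentage points, and in the proposed steps free catalyst first opens substrate, then binds open intermediate, before partner releases product.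
- The middle is read in beta too: from 2.00 min to 2.50 min product gains 1.9 points, a reading of 0.494 mM min⁻¹ on 0.650 mM of catalyst, or 0.760 min⁻¹ per catalyst.
- Carrying that pace over is this text's own guess, since no earlier run changes the loading: partner in west lasts 23.7 min, longer than the 12 min allowed, while in north-east it lasts 2.96 min, well inside them.
- In the proposed steps each spent catalyst formed takes one product out of the flask, so product equals partner used less spent catalyst, with one product per partner as the zero of the scale.
- For north-east, 50.0% is the net end level, the product standing once partner is used up and the whole catalyst charge is spent, reckoned as the partner's share less the loading; for east it is 80.0% and for north 70.0%.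
- This text's own row, which takes the whole catalyst charge as spent by the end in the last three flasks, is therefore 45.6% for west, reckoned from the pace, and then the net end levels 80.0%, 70.0% and 50.0%, a course that rises, then falls.
- The forecast gives 50%, 70%, 70% and 52%, with the course rises, then falls, and stands 10 points below this text's row at east; its ground for the fall is that “Spent catalyst also locks up product, one per catalyst, so heavy loading loses up to its own mol%”.
- The flasks give 65.4%, 79.9%, 75.9% and 62.1%, and the course rises, then falls.

    substrate + free catalyst → free catalyst + open intermediate (k = 3.96 L mol⁻¹ s⁻¹)
    free catalyst + product → spent catalyst (k = 0.205 L mol⁻¹ s⁻¹)
    free catalyst + open intermediate ⇌ catalyst intermediate (K = 1250 L mol⁻¹, k = 7.88 L mol⁻¹ s⁻¹)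
    partner + catalyst intermediate → free catalyst + product (k = 36.9 L mol⁻¹ s⁻¹)

- In west at 3.45 min, catalyst intermediate has a half-life of 1.3 s against partner, far shorter than the 0.31 min of free catalyst under the forward step to catalyst intermediate, and at 6.00 min free catalyst, the resting state, holds 73.4% of the catalyst against 7.23% as catalyst intermediate. North-east stands at 62.1% at 12.0 min with 69.8% of its catalyst spent, above its net end level of 50.0%, and holds 50.2% at 120 min, while east, with a net end level of 80.0%, holds 80.0% at 120 min.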